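Time was the first thing I weighed in this flask: target slips into its isomer while it waits, and the share asked for is read after the product has stood.

| setting | north | south-west | north-east | east | birch | oak | larch | maple |
|---|---|---|---|---|---|---|---|---|
| starting material | 0.25 M | 0.25 M | 0.25 M | 0.25 M | 0.25 M (fed, over 20.0 min) | 0.25 M | 0.25 M | 0.25 M |
| second substrate | 0.25 M | 0.12 M | 0.50 M | 0.25 M | 0.250 M | 0.250 M | 0.250 M | 0.250 M |
| reagent | 0.15 M | 0.15 M | 0.15 M | 0.15 M | 0.150 M | 0.150 M (fed, over 20.0 min) | 0.150 M | 0.150 M |
| free catalyst | 12 mM | 12 mM | 12 mM | 24 mM | 12 mM | 12 mM | 12 mM | 12 mM |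
| remark | run made earlier | run made earlier | run made earlier | run made earlier | a stirred flask in which starting material is dosed at a steady rate over 20.0 min without added volume, worked up at 40 min | a stirred flask in which reagent is dosed at a steady rate over 20.0 min without added volume, worked up at 40 min | a closed flask charged with all of it at once and left for 40 min | a single well-mixed tank run continuously and read at steady state, 40 min in it on average |
| time |  |  |  |  | 40 min | 40 min | 40 min |  |

| run | time / min | target / % | isomer of the product / % | starting material / % |
|---|---|---|---|---|
| north | 3.00 | 9.1 | 1.0 | 90.5 |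
| north | 8.00 | 19.3 | 5.3 | 75.6 |
| north | 15.0 | 27.2 | 13.0 | 59.3 |
| north | 40.0 | 20.8 | 34.3 | 40.2 |
| south-west | 3.00 | 8.9 | 0.9 | 89.9 |
| south-west | 8.00 | 19.9 | 4.4 | 74.9 |
| south-west | 15.0 | 27.9 | 13.6 | 58.4 |
| south-west | 25.0 | 30.9 | 25.9 | 42.2 |
| north-east | 3.00 | 9.0 | 0.9 | 90.6 |
| north-east | 8.00 | 19.1 | 5.2 | 75.5 |
| north-east | 15.0 | 26.9 | 12.9 | 60.5 |
| north-east | 25.0 | 26.4 | 24.9 | 45.2 |
| east | 2.00 | 8.9 | 0.7 | 90.0 |
| east | 4.00 | 16.5 | 2.6 | 81.6 |
| east | 10.0 | 30.1 | 10.1 | 60.6 |
| east | 25.0 | 25.8 | 29.3 | 36.5 |

(standard deviation of a reading: 0.3 percentage points)

- the stated concentrations are those of everything mixed, before any reaction; amounts are the same in each set-up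
- what was read earlier has a scatter of 0.3 percentage points, one standard deviation
- the feed brings no volume worth counting
- the earlier runs were made in a closed, stirred flask

1. the set-up with the highest share of target in all that became target or isomer of the product, at the outlet or at the end ("none" if the first two lie within 2 percentage points) (birch / oak / larch / maple / none)
2. share of target in all that became target or isomer of the product, at the outlet or at the end, birch
3. share of target in all that became target or isomer of the product, at the outlet or at the end, oak
4. share of target in all that became target or isomer of the product, at the outlet or at the end, larch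
5. share of target in all that became target or isomer of the product, at the outlet or at the end, maple

I took isomer to come from target and return to it, d[isomer]/dt = kf[target] − kb[isomer], and averaged the south-west and north-east runs. Isomer rose at 0.0121 min⁻¹ of the charge over the first stretch and 0.0121 min⁻¹ over the next, about the same, while mean target rose 4.6 percentage points and mean isomer 10 points. So kb/kf is the ratio of those rises, which puts the limiting share of target at 30.8%, and the first stretch gives λ = kf + kb = 0.0897 min⁻¹. Call N the exchange turns, λ times the time in the vessel: 3.59 for 40 min, well past the crossing from kinetic to thermodynamic control at N equal to one, which lies at 11.2 min.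

Two extremes bound maple: a frozen pair gives a share of 100%, an equilibrated pair gives the limit. Product made at the start of a closed flask keeps exp(−N) of its excess over the limit, 2.77%. The tank's balance keeps one over one plus N, 21.8%, more than that, since part of its product leaves young, and the rate of making target cancels. My reckoning for maple was 45.9%.

The forecast gave 47% for birch, 39% for oak, 37.7% for larch and 46% for maple, with a limit near 35% where mine was 30.8%, and chose none: “Birch and maple lie within 2 points, so none.”

The flask gave 44.8% for birch, 39.7% for oak, 38.4% for larch and 47.6% for maple, so maple came first, 2.8 points ahead of birch, beyond the margin.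

    starting material + free catalyst ⇌ catalyst intermediate A (K = 762 M⁻¹, k = 21.6 M⁻¹ min⁻¹)
    reagent + catalyst intermediate A → free catalyst + target (k = 1000 M⁻¹ min⁻¹)
    second substrate + free catalyst ⇌ catalyst intermediate B (K = 1.68 M⁻¹, k = 14.7 M⁻¹ min⁻¹)
    reagent + catalyst intermediate B → free catalyst + second product (k = 15.0 M⁻¹ min⁻¹)
    2 free catalyst ⇌ resting dimer, settled at all times (K = 1850 M⁻¹)
    target ⇌ isomer of the product (K = 2.00, k = 0.0614 min⁻¹)

Back-mixing is one part of maple's lead: without it the share is 38.4% in place of 47.6%, the young product my 45.9% counted on. The return of isomer to target is the main reason larch reads 38.4% and not 17.2%, and larch left for 400 min has N of 35.9, with a share of 33.3%.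

Readings and results are calculated for an exercise, and the scatter is random.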